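The numbers in the tables stem from a simulated flask for an exercise, noise included.

At 8.0 d, which is 192 h, the dawn flask reaches its last reading, so the question is what a further 8.0 d can still bring.

| setting | dawn | winter | flask |
|---|---|---|---|
| substrate | 0.50 M | 0.50 M | 0.50 M |
| coupling partner | 0.50 M | 0.50 M | 0.500 M |
| protic impurity | 0.10 M | 0.20 M | 0.100 M |
| remark | the very flask that is asked about, followed so far | run made earlier |  |
| time |  |  | 8.0 d |

| run | time / h | product / % |
|---|---|---|
| dawn | 15.0 | 48.6 |
| dawn | 25.0 | 55.8 |
| dawn | 40.0 | 62.7 |
| dawn | 60.0 | 68.6 |
| dawn | 72.0 | 70.8 |
| dawn | 120 | 75.1 |
| dawn | 192 | 77.9 |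
| winter | 2.00 | 24.3 |
| winter | 4.00 | 29.8 |
| winter | 6.00 | 32.0 |
| winter | 8.00 | 33.4 |
| winter | 10.0 | 36.1 |
| winter | 12.0 | 38.1 |
| winter | 15.0 | 41.0 |

(each reading ± 0.5 percentage points)

* product, in percent of the substrate first charged, at 8.0 d
* which option adds most product ("none" when 2 percentage points or less is all one gets) (cedar / oak / ash / larch / none)
* product present, in percent of the substrate first charged, after oak
* product present, in percent of the substrate first charged, after larch

- cedar: at 8.0 d add substrate, 50.0 % of the amount charged, then wait 8.0 d
- oak: change nothing and wait 8.0 d more
- ash: at 8.0 d add coupling partner, 100 % of the amount charged, then wait 8.0 d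
- larch: at 8.0 d take out 90 % of the released group then present, then wait 8.0 d

- what is added takes up no volume worth counting
- what may be going on: substrate + coupling partner <-> product + released group; coupling partner + protic impurity -> quenched reagent; released group -> by-product carried off

Coupling partner has two takers: substrate, which it turns into product, and protic impurity, which turns it into quenched reagent. At 15.0 h the dawn flask reads 48.6 % product and the winter flask, with its doubled impurity, 41.0 %, lower by 7.6 percentage points. The reckoning here assumes that each impurity quenches one coupling partner. That leaves the dawn flask 0.400 M of coupling partner, less than its 0.50 M of substrate, which makes coupling partner the limiting reagent. The ceiling C is surviving coupling partner over substrate charged, 80.0 %.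

Let g be C minus product. A gap that shrinks by a fixed factor per hour (first-order decay) falls steadily in powers of ten, so one asks how long each power takes. In the dawn flask, g reads 4.9 points at 120 h and 2.1 points at 192 h, so one power of ten takes about 196 h, a value read from scattered readings. The further 192 h is close to that stretch, so oak should leave g at 0.22 points, which is 79.8 % product. Larch and cedar add no coupling partner, so C stays put, and larch should land between oak and C. Ash takes surviving coupling partner past the substrate charged, which opens up to 22 points more. This reckoning therefore says 77.9 % now, and ash.

The forecast gives 77.8 % now, 79.7 % after oak, 79.8 % after larch, and ash: “Only fresh coupling partner lifts it”. For oak, this reckoning gives 79.8 % against its 79.7 %.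

The flask gives 78.1 % at 8.0 d, 79.8 % after oak, 79.8 % after larch, and ash adds 22 points.

    substrate + coupling partner ⇌ product + released group (K = 0.280, k = 0.690 /M/h)
    coupling partner + protic impurity → quenched reagent (k = 5.10 /M/h)
    released group → by-product carried off (k = 0.190 /h)

At 192 h, coupling partner in the asked flask stands at 1.9 % of its charge, which is 1.9 points of the substrate charged, and C minus product is 1.9 points. A neighbouring flask charged with 0.85 M of substrate, its coupling partner and impurity unchanged, has C at 47.1 %, and it holds 47.1 % product at 8.0 d.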